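**Retrosynthetic overview**

- The strategy rests on the methoxy group at C3 of the furan ring, next to the aryl-bearing C2. Its C3–O bond is made on the C2=C3 enol-ether bond of the 3-unsubstituted benzofuran, the most easily oxidised site of the molecule.
- Target ⇐ bis-silyl ether (fluoride) ⇐ 2,3-dimethoxy-2,3-dihydrobenzofuran (acid, loss of methanol from C2/C3) ⇐ 3-H benzofuran by two-electron anodic oxidation in methanol (C3–O and a sacrificial C2–O bond; no ring formed).
- 3-H benzofuran ⇐ C5 bromide + prenylboronate (Suzuki–Miyaura) ⇐ benzofurandiol (silylation).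
- The furan ring is the only ring formed: Sonogashira coupling at C–I, then 5-endo-dig O–C2 closure, from 4-bromo-6-iodoresorcinol and the isovanillin-derived alkyne. Both benzene rings are bought.
- Iodoresorcinol ⇐ 4-bromoresorcinol (iodination); alkyne ⇐ isovanillin (Seyferth–Gilbert homologation).

Key step: step 6

Assumption: the target is achiral, so the two stereocentres of the anodic adduct are formed as a racemate, probably as a cis/trans mixture. The trans isomer is drawn, and both isomers converge in step 7.

**Route**

Step 1
Reactants: 1 4-bromoresorcinol (4-bromobenzene-1,3-diol)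
Product: 2 4-bromo-6-iodobenzene-1,3-diol
Conditions: NIS (1.0 equiv), TsOH (cat.), MeCN, 0 °C
Reagents that add atoms: N-iodosuccinimide, O=C1CCC(=O)N1I
Why: Electrophilic aromatic iodination, in which C6 is para to the C3 hydroxyl and ortho to the C1 hydroxyl while C2 is wedged between both hydroxyls, so one equivalent of reagent under mild acid catalysis should deliver the 6-iodide.

Step 2
Reactants: 3 isovanillin (3-hydroxy-4-methoxybenzaldehyde)
Product: 4 5-ethynyl-2-methoxyphenol
Conditions: dimethyl (1-diazo-2-oxopropyl)phosphonate, K2CO3, MeOH, rt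
Reagents that add atoms: dimethyl (1-diazo-2-oxopropyl)phosphonate, COP(=O)(OC)C(=[N+]=[N-])C(C)=O
Why: Seyferth–Gilbert homologation in its Ohira–Bestmann form, in which methoxide deacetylates the reagent, the diazomethylphosphonate anion olefinates the aldehyde and the diazoalkene loses dinitrogen with a 1,2-hydride shift to the terminal alkyne; the meta phenoxide is not conjugated to the aldehyde and should not slow the addition.

Step 3
Reactants: 2 4-bromo-6-iodobenzene-1,3-diol; 4 5-ethynyl-2-methoxyphenol
Product: 6 5-bromo-2-(3-hydroxy-4-methoxyphenyl)-1-benzofuran-6-ol, via alkynylresorcinol 5 (not isolated)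
Conditions: Pd(PPh3)2Cl2 (cat.), CuI (cat.), Et3N, DMF (degassed), rt then 70 °C
Reagents that add atoms: none
Why: Sonogashira coupling at the C–I bond, which adds to zerovalent palladium far faster than the C–Br bond, followed by copper/amine-promoted 5-endo-dig attack of the neighbouring hydroxyl on the alkyne (the classical one-pot benzofuran synthesis from ortho-iodophenols); only the hydroxyl ortho to the alkyne can close the ring.

Step 4
Reactants: 6 5-bromo-2-(3-hydroxy-4-methoxyphenyl)-1-benzofuran-6-ol
Product: 7 5-bromo-2-{4-methoxy-3-[(triisopropylsilyl)oxy]phenyl}-6-[(triisopropylsilyl)oxy]-1-benzofuran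
Conditions: TIPSCl, imidazole, DMAP (cat.), DMF, 40 °C
Reagents that add atoms: chlorotriisopropylsilane, CC(C)[Si](Cl)(C(C)C)C(C)C
Why: Imidazole-mediated O-silylation of both phenols, the bulky triisopropylsilyl group being chosen to withstand aqueous phosphate, buffered methanol at the anode and pyridinium tosylate, and to keep the C6 oxygen from adding to the prenyl alkene later.

Step 5
Reactants: 7 5-bromo-2-{4-methoxy-3-[(triisopropylsilyl)oxy]phenyl}-6-[(triisopropylsilyl)oxy]-1-benzofuran; 8 prenylboronic acid pinacol ester
Product: 9 2-{4-methoxy-3-[(triisopropylsilyl)oxy]phenyl}-5-(3-methylbut-2-en-1-yl)-6-[(triisopropylsilyl)oxy]-1-benzofuran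
Conditions: Pd(OAc)2 (cat.), tBuXPhos (cat.), K3PO4, MeCN/H2O, 70 °C
Reagents that add atoms: none
Why: Suzuki–Miyaura coupling of an allylboronate, in which the allylpalladium formed on transmetallation equilibrates through the π-allyl form and a bulky di-tert-butyl biarylphosphine directs reductive elimination to the unhindered CH2 terminus, giving the linear prenyl arene and not the 1,1-dimethylallyl isomer.

Step 6
Reactants: 9 2-{4-methoxy-3-[(triisopropylsilyl)oxy]phenyl}-5-(3-methylbut-2-en-1-yl)-6-[(triisopropylsilyl)oxy]-1-benzofuran
Product: 10 racemic trans-2,3-dimethoxy-2-{4-methoxy-3-[(triisopropylsilyl)oxy]phenyl}-5-(3-methylbut-2-en-1-yl)-6-[(triisopropylsilyl)oxy]-2,3-dihydro-1-benzofuran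
Conditions: reticulated vitreous carbon anode, Pt cathode, divided cell, Et4NOTs (0.1 M), 2,6-lutidine (excess), MeOH/CH2Cl2 4:1, constant potential at the first anodic wave of 9 (set by cyclic voltammetry, Ag/AgCl reference), about 2 F/mol, 0 °C, dilute
Reagents that add atoms: methanol, CO
Why: The 2-arylbenzofuran π-system of 9 (C2=C3 conjugated with O1, the benzo ring with its C6 silyloxy group, and the 4-methoxyaryl ring) should give up one electron at a potential well below that of the isolated trisubstituted prenyl alkene or of either alkoxyarene alone; methanol adds to the radical cation, the resulting radical is oxidised at once to a cation (at C2 an oxocarbenium ion stabilised by O1 and the aryl ring), a second methanol is captured, and 2,6-lutidine takes up both protons. The closest known reaction type is the anodic 2,3-dimethoxylation of furans and benzofurans in methanol (the electrochemical Clauson-Kaas-type addition), applied here to a 2-aryl member of that class. No ring is closed, and the step forms only the C3–O bond and the C2–O bond. C2 and C3 become stereocentres without absolute control (racemate); their relative configuration is fixed when the second methanol attacks the planar cation anti to the methoxy group already in place, which should favour the trans adduct, and the cis adduct serves equally because both centres are flattened again in step 7. The step needs selectivity for the C2=C3 bond over the prenyl alkene, over the two alkoxyarene rings and over the product; the extended conjugation of 9 secures the first two, and 10, having lost that conjugation, is harder to oxidise than 9 and should survive at the chosen potential. Excess lutidine keeps the anolyte from turning acidic so that 10 does not shed methanol in the cell to give the more oxidisable 11, and dilution in methanol suppresses coupling of two radical cations through C3.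

Step 7
Reactants: 10 racemic 2,3-dimethoxy-2,3-dihydrobenzofuran adduct
Product: 11 3-methoxy-2-{4-methoxy-3-[(triisopropylsilyl)oxy]phenyl}-5-(3-methylbut-2-en-1-yl)-6-[(triisopropylsilyl)oxy]-1-benzofuran
Conditions: PPTS (cat.), toluene, 4 Å molecular sieves, 60 °C
Reagents that add atoms: none
Why: Acid-catalysed E1 loss of methanol from a mixed ketal, in which the C2 methoxy group ionises to the O1- and aryl-stabilised oxocarbenium ion far more readily than the benzylic C3 ether, and C3 carries the only proton that can be lost, so the benzofuran is restored with the methoxy group on C3; both stereocentres of 10 are erased.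

Step 8
Reactants: 11 3-methoxy-2-{4-methoxy-3-[(triisopropylsilyl)oxy]phenyl}-5-(3-methylbut-2-en-1-yl)-6-[(triisopropylsilyl)oxy]-1-benzofuran
Product: 12 2-(3-hydroxy-4-methoxyphenyl)-3-methoxy-5-(3-methylbut-2-en-1-yl)-1-benzofuran-6-ol (CNP0278880.0)
Conditions: Bu4NF, AcOH, THF, 0 °C, under argon
Reagents that add atoms: none
Why: Fluoride-induced cleavage of both aryl silyl ethers, buffered with acetic acid so that the electron-rich phenoxides are protonated at once and neither the prenyl alkene nor the 3-methoxy enol ether is exposed to strong acid or base.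

**Compound list**

1 | 4-bromoresorcinol (4-bromobenzene-1,3-diol) | Oc1ccc(Br)c(O)c1 | starting material
2 | 4-bromo-6-iodobenzene-1,3-diol | Oc1cc(O)c(I)cc1Br | intermediate
3 | isovanillin | COc1ccc(C=O)cc1O | starting material
4 | 5-ethynyl-2-methoxyphenol | COc1ccc(C#C)cc1O | intermediate
5 | 4-bromo-6-[(3-hydroxy-4-methoxyphenyl)ethynyl]benzene-1,3-diol (alkynylresorcinol, not isolated) | COc1ccc(C#Cc2cc(Br)c(O)cc2O)cc1O | intermediate
6 | 5-bromo-2-(3-hydroxy-4-methoxyphenyl)-1-benzofuran-6-ol | COc1ccc(-c2cc3cc(Br)c(O)cc3o2)cc1O | intermediate
7 | 5-bromo-2-{4-methoxy-3-[(triisopropylsilyl)oxy]phenyl}-6-[(triisopropylsilyl)oxy]-1-benzofuran | COc1ccc(-c2cc3cc(Br)c(O[Si](C(C)C)(C(C)C)C(C)C)cc3o2)cc1O[Si](C(C)C)(C(C)C)C(C)C | intermediate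
8 | prenylboronic acid pinacol ester | CC(C)=CCB1OC(C)(C)C(C)(C)O1 | starting material
9 | 2-{4-methoxy-3-[(triisopropylsilyl)oxy]phenyl}-5-(3-methylbut-2-en-1-yl)-6-[(triisopropylsilyl)oxy]-1-benzofuran | COc1ccc(-c2cc3cc(CC=C(C)C)c(O[Si](C(C)C)(C(C)C)C(C)C)cc3o2)cc1O[Si](C(C)C)(C(C)C)C(C)C | intermediate
10 | racemic trans-2,3-dimethoxy-2-{4-methoxy-3-[(triisopropylsilyl)oxy]phenyl}-5-(3-methylbut-2-en-1-yl)-6-[(triisopropylsilyl)oxy]-2,3-dihydro-1-benzofuran (one enantiomer drawn) | CO[C@H]1c2cc(CC=C(C)C)c(O[Si](C(C)C)(C(C)C)C(C)C)cc2O[C@@]1(OC)c1ccc(OC)c(O[Si](C(C)C)(C(C)C)C(C)C)c1 | intermediate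
11 | 3-methoxy-2-{4-methoxy-3-[(triisopropylsilyl)oxy]phenyl}-5-(3-methylbut-2-en-1-yl)-6-[(triisopropylsilyl)oxy]-1-benzofuran | COc1ccc(-c2oc3cc(O[Si](C(C)C)(C(C)C)C(C)C)c(CC=C(C)C)cc3c2OC)cc1O[Si](C(C)C)(C(C)C)C(C)C | intermediate
12 | 2-(3-hydroxy-4-methoxyphenyl)-3-methoxy-5-(3-methylbut-2-en-1-yl)-1-benzofuran-6-ol | COc1ccc(-c2oc3cc(O)c(CC=C(C)C)cc3c2OC)cc1O | target

**Step count**

Total steps: 8. Longest linear sequence: 7 steps (1 → 2 → 6 → 7 → 9 → 10 → 11 → 12; the branch from 3 through 4 is equally long).

**Steps most likely to fail**

Step 6 (anodic dimethoxylation). The adduct may lose methanol in the anolyte and the resulting benzofuran may then be over-oxidised. Two radical cations may couple through C3, the C6 silyl group may be lost from the oxidised intermediate, the prenyl alkene may be oxidised if the potential drifts, and the anode may passivate. The fallback sets out from bromide 7, before the prenyl alkene is present, because the oxidant would also epoxidise that alkene. Dimethyldioxirane in acetone at −40 °C should epoxidise the C2=C3 bond to the cis-fused epoxide F1. On warming over silica gel its C2–O bond should open to the O1/aryl-stabilised cation, and a 1,2-hydride shift from C3 to C2 should give the 2-arylbenzofuran-3(2H)-one F2. Its potassium enolate (KHMDS, THF/DMPU, −78 °C) should be methylated on oxygen by methyl triflate, the hard electrophile and the gain of aromaticity favouring O- over C-alkylation, to give the 5-bromo-3-methoxybenzofuran F3. Suzuki–Miyaura coupling of F3 with 8 under the conditions of step 5 comes back to the route at 11.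

Step 5 (prenylation). The allyl unit may be transferred through its γ-carbon to give the 1,1-dimethylallyl isomer, the boronate may protodeboronate, and the phosphate base may strip a silyl group. The fallback sets out from 7. Suzuki–Miyaura coupling with allylboronic acid pinacol ester (Pd(dppf)Cl2, K3PO4, THF/H2O, 70 °C), whose symmetrical allyl group raises no regiochemical question, should give the 5-allyl compound F4. Cross-metathesis of F4 with excess 2-methyl-2-butene and second-generation Grubbs catalyst in CH2Cl2 at 40 °C should then exchange the terminal CH2 for the isopropylidene group and come back to the route at 9. The benzofuran C2=C3 bond is not a metathesis partner.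

Step 3 (coupling and ring closure on unprotected phenols). Oxidative addition into the electron-rich iodophenoxide may be slow, the alkyne may homocouple oxidatively, ring closure may stop at 5, and forcing may bring in the bromide. The fallback sets out from 2 and separates coupling from ring closure. Acetylation (Ac2O, pyridine) should give the diacetate F5, whose C–I bond is more electrophilic and carries no free phenoxide. Sonogashira coupling of F5 with 4 at room temperature (Pd(PPh3)2Cl2, CuI, Et3N, THF) should give the diarylalkyne diacetate F6. Cs2CO3 in MeOH/DMF at 60 °C should then cleave both acetates and close the furan ring by 5-endo-dig attack of the liberated phenoxide, coming back to the route at 6.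

**Further compounds**

F1 | step 6 | racemic cis-fused 2,3-epoxide of 7 (5-bromo-2,3-epoxy-2-{4-methoxy-3-[(triisopropylsilyl)oxy]phenyl}-6-[(triisopropylsilyl)oxy]-2,3-dihydro-1-benzofuran; one enantiomer drawn) | COc1ccc([C@@]23O[C@@H]2c2cc(Br)c(O[Si](C(C)C)(C(C)C)C(C)C)cc2O3)cc1O[Si](C(C)C)(C(C)C)C(C)C
F2 | step 6 | racemic 5-bromo-2-{4-methoxy-3-[(triisopropylsilyl)oxy]phenyl}-6-[(triisopropylsilyl)oxy]-1-benzofuran-3(2H)-one | COc1ccc(C2Oc3cc(O[Si](C(C)C)(C(C)C)C(C)C)c(Br)cc3C2=O)cc1O[Si](C(C)C)(C(C)C)C(C)C
F3 | step 6 | 5-bromo-3-methoxy-2-{4-methoxy-3-[(triisopropylsilyl)oxy]phenyl}-6-[(triisopropylsilyl)oxy]-1-benzofuran | COc1ccc(-c2oc3cc(O[Si](C(C)C)(C(C)C)C(C)C)c(Br)cc3c2OC)cc1O[Si](C(C)C)(C(C)C)C(C)C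
F4 | step 5 | 5-allyl-2-{4-methoxy-3-[(triisopropylsilyl)oxy]phenyl}-6-[(triisopropylsilyl)oxy]-1-benzofuran | COc1ccc(-c2cc3cc(CC=C)c(O[Si](C(C)C)(C(C)C)C(C)C)cc3o2)cc1O[Si](C(C)C)(C(C)C)C(C)C
F5 | step 3 | 4-bromo-6-iodo-1,3-phenylene diacetate | CC(=O)Oc1cc(OC(C)=O)c(I)cc1Br
F6 | step 3 | 4-bromo-6-[(3-hydroxy-4-methoxyphenyl)ethynyl]-1,3-phenylene diacetate | COc1ccc(C#Cc2cc(Br)c(OC(C)=O)cc2OC(C)=O)cc1O
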